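**Retrosynthetic overview**
1. Target 11 is a 2‑aryl‑3‑(hydroxymethyl)‑4‑benzyl‑oxolane (2,3‑trans, 3,4‑cis). Its only non‑aromatic ring, O1–C2–C3–C4–C5, is closed last by making the C3–C4 bond.
2. Enabling feature: the C3–C4 bond lies between an exocyclic CH2OH on C3 and an exocyclic ArCH2 on C4, and C5–O1–C2 is an allyl benzyl ether. HO–CH2–C3 is the trace of a terminal epoxide opened to a C3 radical; C4–CH2Ar is the trace of a styrene that accepts it 5‑exo.
3. Key precursor: the acyclic epoxy cinnamyl ether 8 with one relevant stereocentre (future C2). Ti(III) epoxide opening, 5‑exo radical cyclisation and protonation set C3 and C4 and free the CH2OH in one operation.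
4. 8 comes from epoxy alcohol 4 and cinnamyl bromide 7 (Williamson). 4 comes from Sharpless kinetic resolution of the racemic aryl vinyl carbinol 3 (aldehyde 1 + vinyl Grignard 2), the only catalyst‑set centre.
5. 7 comes from methyl 3,4‑dimethoxycinnamate 5 by reduction and bromination; both arenes are bought.

Key step: step 6

Remark: oxolane numbering is O1, C2 (aryl), C3 (CH2OH), C4 (benzyl), C5. The epoxide carbon of 4 and 8 is drawn with a defined configuration, but it becomes a planar radical centre in step 6 and carries no information into the target. Titanium species are written in SMILES with σ‑bonded cyclopentadienyl rings.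

**Step 1**
Reactants: 1 3,4,5‑trimethoxybenzaldehyde; 2 vinylmagnesium bromide
Product: 3 rac‑1‑(3,4,5‑trimethoxyphenyl)prop‑2‑en‑1‑ol
Conditions: 2 (1.2 equiv, 1 M in THF), THF, −78 to 0 °C; sat. aq. NH4Cl
Reagents that add atoms: vinylmagnesium bromide (compound 2), C=C[Mg]Br
Why: Grignard 1,2‑addition to the aryl aldehyde gives the secondary allylic alcohol; no stereocontrol is needed because step 2 resolves it.

**Step 2**
Reactants: 3 rac‑1‑(3,4,5‑trimethoxyphenyl)prop‑2‑en‑1‑ol
Product: 4 (S)‑[(R)‑oxiran‑2‑yl](3,4,5‑trimethoxyphenyl)methanol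
Conditions: Ti(OiPr)4 (0.2 equiv), L‑(+)‑DIPT (0.24 equiv), t‑BuOOH (0.45 equiv, anhydrous in isooctane), 4 Å MS, CH2Cl2, −20 °C; citric acid work‑up; chromatography removes unreacted (S)‑3
Reagents that add atoms: tert‑butyl hydroperoxide, CC(C)(C)OO
Why: Sharpless kinetic resolution (Katsuki–Sharpless epoxidation of a secondary allylic alcohol): with L‑(+)‑DIPT the (R)‑enantiomer of 3 should be the fast one and be epoxidised to the erythro epoxy alcohol, so limiting oxidant should convert it selectively and leave (S)‑3; the carbinol centre fixed here becomes C2 of the target.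

**Step 3**
Reactants: 5 methyl (E)‑3‑(3,4‑dimethoxyphenyl)prop‑2‑enoate
Product: 6 (E)‑3‑(3,4‑dimethoxyphenyl)prop‑2‑en‑1‑ol
Conditions: DIBAL‑H (2.2 equiv), CH2Cl2, −78 to 0 °C; aq. Rochelle salt
Reagents that add atoms: none
Why: DIBAL‑H 1,2‑reduction of the conjugated ester gives the allylic alcohol and leaves the E‑alkene untouched.

**Step 4**
Reactants: 6 (E)‑3‑(3,4‑dimethoxyphenyl)prop‑2‑en‑1‑ol
Product: 7 4‑[(E)‑3‑bromoprop‑1‑en‑1‑yl]‑1,2‑dimethoxybenzene
Conditions: PBr3 (0.4 equiv), Et2O, 0 °C; used crude at once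
Reagents that add atoms: phosphorus tribromide, BrP(Br)Br
Why: Bromination of the allylic alcohol through its phosphite ester; the conjugated linear E‑bromide is the thermodynamically preferred allylic isomer.

**Step 5**
Reactants: 4 (S)‑[(R)‑oxiran‑2‑yl](3,4,5‑trimethoxyphenyl)methanol; 7 4‑[(E)‑3‑bromoprop‑1‑en‑1‑yl]‑1,2‑dimethoxybenzene
Product: 8 (2R)‑2‑[(S)‑{[(E)‑3‑(3,4‑dimethoxyphenyl)prop‑2‑en‑1‑yl]oxy}(3,4,5‑trimethoxyphenyl)methyl]oxirane
Conditions: NaH (1.2 equiv), 7 (1.3 equiv), Bu4NI (0.1 equiv), THF, −20 to 0 °C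
Reagents that add atoms: none
Why: Williamson etherification (SN2 of the sodium alkoxide on the primary allylic bromide); low temperature, an aprotic medium and a reactive electrophile should let O‑alkylation outrun epoxide migration, and the carbinol centre is not touched.

**Step 6**
Reactants: 8 (2R)‑2‑[(S)‑{[(E)‑3‑(3,4‑dimethoxyphenyl)prop‑2‑en‑1‑yl]oxy}(3,4,5‑trimethoxyphenyl)methyl]oxirane
Product: 11 [(2R,3S,4S)‑4‑(3,4‑dimethoxybenzyl)‑2‑(3,4,5‑trimethoxyphenyl)oxolan‑3‑yl]methanol (target), via β‑titanoxy radical 9 (not isolated), via cyclised benzyltitanium alkoxide 10 (not isolated)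
Conditions: Cp2TiCl2 (2.5 equiv), Zn dust, THF, rt (green Cp2TiCl solution added dropwise to 8, 0.02 M in THF); then 1 M HCl, 0 °C
Reagents that add atoms: none
Why: Cp2TiCl transfers one electron to the epoxide of 8, which opens homolytically at its more substituted carbon to the secondary β‑titanoxy radical 9 (the epoxide stereocentre is erased, so only the carbinol centre carries information); 9 adds to the (E)‑styrene to make the C3–C4 bond and the oxolane ring, a second Cp2TiCl captures the benzylic radical as organotitanium 10, and HCl protonates the C–Ti and O–Ti bonds to give the benzyl CH2 and the CH2OH. The closest known reaction type is the titanocene(III) epoxide‑opening radical cyclisation (Nugent–RajanBabu reagent), established for epoxy cinnamyl ethers leading to this 2‑aryl‑3‑hydroxymethyl‑4‑benzyl‑oxolane class. The ring closes in the 5‑exo‑trig mode through a Beckwith–Houk chair‑like transition state. C3 and C4 are both set in this one event by the C2 aryl group: it sits pseudo‑equatorial, the CH2OTi group on the radical carbon turns anti to it (2,3‑trans), and the alkene adds on the face that places the forming CH–Ar′ carbon cis to the C3 substituent and trans to the C2 aryl (3,4‑cis, 2,4‑trans; the cis preference of 1‑substituted and the trans preference of 2‑substituted hex‑5‑enyl radicals act in the same direction here). The step needs ring closure to outrun reduction of 9 by Ti(III) and exo to beat endo attack: the oxygen in the tether and the radical‑stabilising aryl on the alkene terminus should make the 5‑exo addition fast and regioselective, and slow addition keeps Ti(III) dilute.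

**Compound list**
1 | 3,4,5‑trimethoxybenzaldehyde | COc1cc(C=O)cc(OC)c1OC | starting material
2 | vinylmagnesium bromide | C=C[Mg]Br | starting material
3 | rac‑1‑(3,4,5‑trimethoxyphenyl)prop‑2‑en‑1‑ol | C=CC(O)c1cc(OC)c(OC)c(OC)c1 | intermediate
4 | (S)‑[(R)‑oxiran‑2‑yl](3,4,5‑trimethoxyphenyl)methanol | O[C@@H](c1cc(OC)c(OC)c(OC)c1)[C@H]1CO1 | intermediate
5 | methyl (E)‑3‑(3,4‑dimethoxyphenyl)prop‑2‑enoate | COC(=O)/C=C/c1ccc(OC)c(OC)c1 | starting material
6 | (E)‑3‑(3,4‑dimethoxyphenyl)prop‑2‑en‑1‑ol | OC/C=C/c1ccc(OC)c(OC)c1 | intermediate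
7 | 4‑[(E)‑3‑bromoprop‑1‑en‑1‑yl]‑1,2‑dimethoxybenzene | BrC/C=C/c1ccc(OC)c(OC)c1 | intermediate
8 | (2R)‑2‑[(S)‑{[(E)‑3‑(3,4‑dimethoxyphenyl)prop‑2‑en‑1‑yl]oxy}(3,4,5‑trimethoxyphenyl)methyl]oxirane | COc1ccc(/C=C/CO[C@@H](c2cc(OC)c(OC)c(OC)c2)[C@H]2CO2)cc1OC | intermediate
9 | β‑titanoxy secondary radical: 8 with the inner epoxide C–O bond cleaved, radical at the future C3, O–TiCp2Cl on the CH2 | COc1ccc(/C=C/CO[C@@H](c2cc(OC)c(OC)c(OC)c2)[CH]CO[Ti](Cl)(C2C=CC=C2)C2C=CC=C2)cc1OC | intermediate
10 | cyclised bis‑titanium(IV) species: O–TiCp2Cl alkoxide of 11 with a C–TiCp2Cl bond at the benzylic carbon of the C4 side chain (that carbon undefined) | COc1ccc(C([Ti](Cl)(C2C=CC=C2)C2C=CC=C2)[C@@H]2CO[C@@H](c3cc(OC)c(OC)c(OC)c3)[C@@H]2CO[Ti](Cl)(C2C=CC=C2)C2C=CC=C2)cc1OC | intermediate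
11 | [(2R,3S,4S)‑4‑(3,4‑dimethoxybenzyl)‑2‑(3,4,5‑trimethoxyphenyl)oxolan‑3‑yl]methanol | COc1ccc(C[C@@H]2CO[C@@H](c3cc(OC)c(OC)c(OC)c3)[C@@H]2CO)cc1OC | target

**Total step count:** 6
**Longest linear sequence:** 4 steps (1, 2, 5, 6; the branch 3, 4, 5, 6 is equally long)

**Steps most likely to fail**

1. Step 6. The β‑titanoxy radical may be reduced by a second Ti(III) before it closes the ring (β‑elimination then removes the oxygen). The benzylic radical may escape capture and dimerise. The facial selectivity of the alkene addition at C4 may be lower than the chair model predicts. The fallback generates the same C3 radical in a tin hydride chain; it sets out from 8 and comes back at 11. The terminal epoxide of 8 is opened at its CH2 with pivalic acid and caesium pivalate (DMF, 80 °C) to give (2R,3S)‑3‑{[(E)‑3‑(3,4‑dimethoxyphenyl)prop‑2‑en‑1‑yl]oxy}‑2‑hydroxy‑3‑(3,4,5‑trimethoxyphenyl)propyl pivalate F1. The secondary hydroxyl is converted with phenyl chlorothionoformate, pyridine and DMAP (CH2Cl2) into the O‑phenyl thionocarbonate F2. Bu3SnH and AIBN, added by syringe pump in refluxing benzene (Barton–McCombie‑type radical generation, then 5‑exo cyclisation and hydrogen transfer from the stannane to the benzylic radical), should give the oxolane pivalate F3. Any C4 epimer can be removed at this stage, and NaOMe in MeOH then gives 11.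

2. Step 2. The rate difference between the enantiomers of an aryl vinyl carbinol may be too small for the epoxide, the product side of a kinetic resolution, to be enantiopure at useful conversion. The monosubstituted alkene epoxidises slowly, and the titanium Lewis acid may open the benzylic epoxy alcohol. The fallback separates resolution from epoxidation; it sets out from 3 and comes back at 4. Immobilised Candida antarctica lipase B with vinyl acetate (MTBE, rt) should acylate the (R)‑enantiomer to (R)‑1‑(3,4,5‑trimethoxyphenyl)prop‑2‑en‑1‑yl acetate F4, leaving (S)‑3. K2CO3 in MeOH gives (R)‑1‑(3,4,5‑trimethoxyphenyl)prop‑2‑en‑1‑ol F5. Hydroxyl‑directed epoxidation (VO(acac)2 cat., t‑BuOOH, CH2Cl2, 0 °C to rt) gives 4 together with its epoxide epimer (S)‑[(S)‑oxiran‑2‑yl](3,4,5‑trimethoxyphenyl)methanol F6. The mixture is used as such in step 5, where F6 gives the epimeric epoxy ether (2S)‑2‑[(S)‑{[(E)‑3‑(3,4‑dimethoxyphenyl)prop‑2‑en‑1‑yl]oxy}(3,4,5‑trimethoxyphenyl)methyl]oxirane F7. Both epimers converge on radical 9 in step 6.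

3. Step 5. The alkoxide of 4 may undergo base‑induced epoxide migration (Payne rearrangement) before it is alkylated, and the electron‑rich allylic bromide 7 may be lost by elimination or solvolysis. The fallback avoids both the alkali alkoxide and the bromide; it sets out from 6 and 4 and comes back at 8. Alcohol 6 is acetylated (Ac2O, pyridine, DMAP) to (E)‑3‑(3,4‑dimethoxyphenyl)prop‑2‑en‑1‑yl acetate F8. 4 is then treated with Et2Zn (0.5 equiv) and F8 under Pd(OAc)2 and 2‑(di‑tert‑butylphosphino)biphenyl catalysis (THF, rt). This palladium‑catalysed allylic etherification with a zinc alkoxide should attack the less hindered terminus of the π‑allyl complex and give the linear E ether 8.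

**Further compounds**
F1 | step 6 | (2R,3S)‑3‑{[(E)‑3‑(3,4‑dimethoxyphenyl)prop‑2‑en‑1‑yl]oxy}‑2‑hydroxy‑3‑(3,4,5‑trimethoxyphenyl)propyl pivalate | COc1ccc(/C=C/CO[C@@H](c2cc(OC)c(OC)c(OC)c2)[C@H](O)COC(=O)C(C)(C)C)cc1OC
F2 | step 6 | (2R,3S)‑3‑{[(E)‑3‑(3,4‑dimethoxyphenyl)prop‑2‑en‑1‑yl]oxy}‑2‑[(phenoxycarbonothioyl)oxy]‑3‑(3,4,5‑trimethoxyphenyl)propyl pivalate | COc1ccc(/C=C/CO[C@@H](c2cc(OC)c(OC)c(OC)c2)[C@H](OC(=S)Oc2ccccc2)COC(=O)C(C)(C)C)cc1OC
F3 | step 6 | [(2R,3S,4S)‑4‑(3,4‑dimethoxybenzyl)‑2‑(3,4,5‑trimethoxyphenyl)oxolan‑3‑yl]methyl pivalate | COc1ccc(C[C@@H]2CO[C@@H](c3cc(OC)c(OC)c(OC)c3)[C@@H]2COC(=O)C(C)(C)C)cc1OC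
F4 | step 2 | (R)‑1‑(3,4,5‑trimethoxyphenyl)prop‑2‑en‑1‑yl acetate | CC(=O)O[C@@H](c1cc(OC)c(OC)c(OC)c1)C=C
F5 | step 2 | (R)‑1‑(3,4,5‑trimethoxyphenyl)prop‑2‑en‑1‑ol | O[C@@H](c1cc(OC)c(OC)c(OC)c1)C=C
F6 | step 2 | (S)‑[(S)‑oxiran‑2‑yl](3,4,5‑trimethoxyphenyl)methanol | O[C@@H](c1cc(OC)c(OC)c(OC)c1)[C@@H]1CO1
F7 | step 2 | (2S)‑2‑[(S)‑{[(E)‑3‑(3,4‑dimethoxyphenyl)prop‑2‑en‑1‑yl]oxy}(3,4,5‑trimethoxyphenyl)methyl]oxirane | COc1ccc(/C=C/CO[C@@H](c2cc(OC)c(OC)c(OC)c2)[C@@H]2CO2)cc1OC
F8 | step 5 | (E)‑3‑(3,4‑dimethoxyphenyl)prop‑2‑en‑1‑yl acetate | CC(=O)OC/C=C/c1ccc(OC)c(OC)c1
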